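**Direct plan and its weak points**

A direct plan would make methyl olivetolate A1 by Michael–Dieckmann annulation of dimethyl malonate with non-3-en-2-one and bromine-mediated aromatisation, and would use A1 for both rings. O-Methylation and saponification would give 2,4-dimethoxy-6-pentylbenzoic acid A2; hydrolysis with decarboxylation to olivetol A3, re-carboxylation to olivetolic acid A4 and benzylation would give benzyl olivetolate A5. A trifluoroacetic mixed anhydride of A2 would acylate A5 to the benzyl depside A6, and hydrogenolysis would end the route.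
- The decarboxylation of A1 to A3 followed by carboxylation back to A4 would remove and then reinstall the same carboxyl carbon: a run of steps that builds nothing.
- The union of A2 with A5 would be a late acyl transfer from a di-ortho-substituted, electron-rich acid: slow, open to ring acylation or trifluoroacetylation, and selective for 4-OH over 2-OH only through a hydrogen bond.
- The saponification to A2 would need KOH in hot DMSO on a hindered ester of a resorcylate that decarboxylates easily.

**Retrosynthetic overview**

Both rings are 6-pentyl-β-resorcylates: C1 (carrying the carboxyl carbon) sits between C6-pentyl and C2-O, with C4-O para. A (4+2) cycloaddition of an oct-2-ynoate (C1, C6, carboxyl carbon, pentyl) with a 1,1,3-trioxygenated buta-1,3-diene (C2 to C5, both oxygens already differentiated) writes this pattern in one operation.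
Key disconnection: the C1–C2 and C5–C6 bonds of ring B, cut in the intact depside. Ring B is grown on the aryl oct-2-ynoate 8 with diene 12, so the hindered aroyl ester is never made by acyl transfer; the depside C–O bond is closed earlier with unhindered oct-2-ynoic acid.
Ring order: ring A first, by the same cycloaddition (allyl oct-2-ynoate 2 with bis(silyloxy) diene 4, giving free 2-OH and 4-OH and an allyl ester), then ring B on the 4-oxygen of ring A.
No carboxyl group is removed and put back, no hindered ester is saponified, and the end game is a room-temperature methylation and a neutral deallylation.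

Key step: step 7

Remarks: ring A is the hydroxy acid ring, ring B the dimethoxybenzoyl ring; locants in each ring count from the carbon that bears the carboxyl carbon. The target has no stereocentre. Assumption: methyl 3-(trimethylsilyloxy)but-2-enoate 3, the silyl enol ether of methyl acetoacetate, is taken as a catalogue compound (E/Z mixture acceptable).

**Route**

Step 1
Reactants: 1 oct-2-ynoic acid
Product: 2 allyl oct-2-ynoate
Conditions: allyl bromide (1.2 equiv), KHCO3 (1.5 equiv), DMF, rt, 16 h
Reagents that add atoms: allyl bromide, C=CCBr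
Why: SN2 O-alkylation of the potassium carboxylate by the allylic halide should give the ester, bicarbonate being too weak a base to isomerise the alk-2-ynoate to an allene.

Step 2
Reactants: 3 methyl 3-(trimethylsilyloxy)but-2-enoate
Product: 4 1-methoxy-1,3-bis(trimethylsilyloxy)buta-1,3-diene
Conditions: LiN(iPr)2 (1.1 equiv), THF, −78 °C, 1 h; TMSCl (1.3 equiv), −78 °C → rt; filtration under N2, distillation
Reagents that add atoms: chlorotrimethylsilane, C[Si](C)(C)Cl
Why: Kinetic γ-deprotonation of the silyl enol ether ester and O-silylation of the resulting dienolate is the standard preparation of 1,3-bis(silyloxy) dienes; the geometry of the ketene acetal is of no consequence for the next step.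

Step 3
Reactants: 2 allyl oct-2-ynoate; 4 1-methoxy-1,3-bis(trimethylsilyloxy)buta-1,3-diene
Product: 7 allyl 2,4-dihydroxy-6-pentylbenzoate, via cycloadduct 5 (not isolated), via bis(trimethylsilyl) ether 6 (not isolated)
Conditions: 4 (2 equiv), toluene, 110 °C, sealed tube, 24 h; then 1 M HCl/THF, rt, 1 h
Reagents that add atoms: none
Why: Diels–Alder benzannulation, in which the CH2 terminus of the diene bonds to the pentyl-bearing β-carbon of the ynoate and the ketene acetal carbon to the α-carbon, followed by 1,4-elimination of methanol and acid desilylation, should give ring A with both phenols free; the racemic ketal stereocentre of 5 is erased on aromatisation.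

Step 4
Reactants: 7 allyl 2,4-dihydroxy-6-pentylbenzoate; 1 oct-2-ynoic acid
Product: 8 allyl 2-hydroxy-4-(oct-2-ynoyloxy)-6-pentylbenzoate
Conditions: 1 (1.05 equiv), DCC (1.1 equiv), DMAP (5 mol %), CH2Cl2, 0 °C → rt, 4 h
Reagents that add atoms: none
Why: Steglich esterification with an unhindered acid should go to the free 4-OH, since the 2-OH is tied up in a hydrogen bond to the allyl ester carbonyl; low temperature and catalytic DMAP hold back conjugate addition of the phenol to the ynoate.

Step 5
Reactants: 9 1,1-dimethoxyethene; 10 acetyl chloride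
Product: 11 4,4-dimethoxybut-3-en-2-one
Conditions: pyridine (1.2 equiv), Et2O, 0 °C → rt, 12 h
Reagents that add atoms: none
Why: C-Acylation of the nucleophilic β-carbon of the ketene acetal by the acylpyridinium salt and loss of HCl to pyridine should give the push–pull β,β-dimethoxy enone (acylation of a ketene acetal with an acid chloride).

Step 6
Reactants: 11 4,4-dimethoxybut-3-en-2-one
Product: 12 1,1-dimethoxy-3-(trimethylsilyloxy)buta-1,3-diene
Conditions: LiN(SiMe3)2 (1.1 equiv), THF, −78 °C; TMSCl (1.2 equiv), −78 °C → rt; distillation
Reagents that add atoms: chlorotrimethylsilane, C[Si](C)(C)Cl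
Why: Kinetic deprotonation of the methyl ketone by a non-nucleophilic amide and O-silylation of the cross-conjugated enolate (silyl enol ether formation) should give the diene without addition to the ketene acetal carbon.

Step 7
Reactants: 8 allyl 2-hydroxy-4-(oct-2-ynoyloxy)-6-pentylbenzoate; 12 1,1-dimethoxy-3-(trimethylsilyloxy)buta-1,3-diene
Product: 16 allyl 2-hydroxy-4-[(4-hydroxy-2-methoxy-6-pentylbenzoyl)oxy]-6-pentylbenzoate, via silyl ether 13 (not isolated), via cycloadduct 14 (not isolated), via bis(trimethylsilyl) ether 15 (not isolated)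
Conditions: TMSCl (1.2 equiv), Et3N (1.3 equiv), toluene, rt, 1 h, filtration and concentration under N2; 12 (2.5 equiv), toluene, 120 °C, sealed tube, 24 h; then 1 M HCl/THF, 0 °C → rt
Reagents that add atoms: none
Why: The electron-rich diene 12 and the electron-poor ynoate of 13 should combine in a thermal normal-demand (4+2) cycloaddition to the cyclohexa-1,4-diene 14, whose ketal carbon loses methanol in a 1,4-elimination to give the arene 15, and acid work-up removes both trimethylsilyl groups. The closest known reaction type is the Diels–Alder benzannulation of alkyl alk-2-ynoates with 1,1-dimethoxy-3-silyloxybuta-1,3-dienes to 6-alkyl-4-hydroxy-2-methoxybenzoates. Ring B is closed by an intermolecular (4+2) cycloaddition that forms C1–C2 and C5–C6 at once, the ynoate supplying C1, C6, the carbonyl carbon and the pentyl chain, the diene supplying C2 to C5 and both ring oxygens. No stereocentre is formed, since the ketal carbon of 14 carries two identical methoxy groups and becomes aromatic. The step needs regioselectivity, which polarity matching should secure: the CH2 terminus of 12, pushed by the 3-silyloxy and the 1,1-dimethoxy groups, bonds to the pentyl-bearing β-carbon of the ynoate, so that the ketal carbon (later C2-OMe) lands next to C1 and the silyloxy carbon para to it. It also needs chemoselectivity, which rests on the transient silyl mask of the ring A phenol (a free OH would protonate the diene), on the unactivated allyl alkene, and on the aryl ester, which makes the ynoate a better dienophile than the alkyl esters of the precedent.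

Step 8
Reactants: 16 allyl 2-hydroxy-4-[(4-hydroxy-2-methoxy-6-pentylbenzoyl)oxy]-6-pentylbenzoate
Product: 17 allyl 4-[(2,4-dimethoxy-6-pentylbenzoyl)oxy]-2-hydroxy-6-pentylbenzoate
Conditions: MeI (1.3 equiv), K2CO3 (1.3 equiv), acetone, rt, 12 h
Reagents that add atoms: iodomethane, CI
Why: Williamson ether synthesis should methylate only the non-chelated, more acidic 4-OH of ring B, because the ring A 2-OH is locked in a hydrogen bond to the allyl ester carbonyl and the hindered depside ester has no nucleophile to fear under these conditions.

Step 9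
Reactants: 17 allyl 4-[(2,4-dimethoxy-6-pentylbenzoyl)oxy]-2-hydroxy-6-pentylbenzoate
Product: 18 2-hydroxy-4-[(2,4-dimethoxy-6-pentylbenzoyl)oxy]-6-pentylbenzoic acid (target)
Conditions: Pd(PPh3)4 (5 mol %), morpholine (3 equiv), THF, rt, 2 h; then 1 M HCl, 0 °C
Reagents that add atoms: none
Why: Tsuji–Trost deallylation, in which zerovalent palladium ionises the allyl ester to a π-allyl complex that morpholine captures, should free the acid at room temperature without touching the di-ortho-substituted aryl ester, the methyl ethers or the decarboxylation-prone β-resorcylic acid.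

**Compound list**

1 | oct-2-ynoic acid | CCCCCC#CC(=O)O | starting material
2 | allyl oct-2-ynoate | CCCCCC#CC(=O)OCC=C | intermediate
3 | methyl 3-(trimethylsilyloxy)but-2-enoate (E/Z mixture) | COC(=O)C=C(C)O[Si](C)(C)C | starting material
4 | 1-methoxy-1,3-bis(trimethylsilyloxy)buta-1,3-diene (ketene acetal geometry not defined) | C=C(O[Si](C)(C)C)C=C(OC)O[Si](C)(C)C | intermediate
5 | allyl 6-methoxy-2-pentyl-4,6-bis(trimethylsilyloxy)cyclohexa-1,4-diene-1-carboxylate (racemic, not isolated) | CCCCCC1=C(C(=O)OCC=C)C(OC)(O[Si](C)(C)C)C=C(O[Si](C)(C)C)C1 | intermediate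
6 | allyl 2-pentyl-4,6-bis(trimethylsilyloxy)benzoate (not isolated) | CCCCCc1cc(O[Si](C)(C)C)cc(O[Si](C)(C)C)c1C(=O)OCC=C | intermediate
7 | allyl 2,4-dihydroxy-6-pentylbenzoate | CCCCCc1cc(O)cc(O)c1C(=O)OCC=C | intermediate
8 | allyl 2-hydroxy-4-(oct-2-ynoyloxy)-6-pentylbenzoate | CCCCCC#CC(=O)Oc1cc(O)c(C(=O)OCC=C)c(CCCCC)c1 | intermediate
9 | 1,1-dimethoxyethene | C=C(OC)OC | starting material
10 | acetyl chloride | CC(=O)Cl | starting material
11 | 4,4-dimethoxybut-3-en-2-one | CC(=O)C=C(OC)OC | intermediate
12 | 1,1-dimethoxy-3-(trimethylsilyloxy)buta-1,3-diene | C=C(O[Si](C)(C)C)C=C(OC)OC | intermediate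
13 | allyl 4-(oct-2-ynoyloxy)-6-pentyl-2-(trimethylsilyloxy)benzoate (not isolated) | CCCCCC#CC(=O)Oc1cc(O[Si](C)(C)C)c(C(=O)OCC=C)c(CCCCC)c1 | intermediate
14 | allyl 4-{[6,6-dimethoxy-2-pentyl-4-(trimethylsilyloxy)cyclohexa-1,4-diene-1-carbonyl]oxy}-6-pentyl-2-(trimethylsilyloxy)benzoate (not isolated) | CCCCCC1=C(C(=O)Oc2cc(O[Si](C)(C)C)c(C(=O)OCC=C)c(CCCCC)c2)C(OC)(OC)C=C(O[Si](C)(C)C)C1 | intermediate
15 | allyl 4-{[2-methoxy-6-pentyl-4-(trimethylsilyloxy)benzoyl]oxy}-6-pentyl-2-(trimethylsilyloxy)benzoate (not isolated) | CCCCCc1cc(O[Si](C)(C)C)cc(OC)c1C(=O)Oc1cc(O[Si](C)(C)C)c(C(=O)OCC=C)c(CCCCC)c1 | intermediate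
16 | allyl 2-hydroxy-4-[(4-hydroxy-2-methoxy-6-pentylbenzoyl)oxy]-6-pentylbenzoate | CCCCCc1cc(O)cc(OC)c1C(=O)Oc1cc(O)c(C(=O)OCC=C)c(CCCCC)c1 | intermediate
17 | allyl 4-[(2,4-dimethoxy-6-pentylbenzoyl)oxy]-2-hydroxy-6-pentylbenzoate | CCCCCc1cc(OC)cc(OC)c1C(=O)Oc1cc(O)c(C(=O)OCC=C)c(CCCCC)c1 | intermediate
18 | 2-hydroxy-4-[(2,4-dimethoxy-6-pentylbenzoyl)oxy]-6-pentylbenzoic acid (achiral) | CCCCCc1cc(OC(=O)c2c(CCCCC)cc(OC)cc2OC)cc(O)c1C(=O)O | target

**Step count and risks**

Total steps: 9. Longest linear sequence: 6 steps (steps 1, 3, 4, 7, 8, 9).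

Steps most likely to fail:

1. Step 7. The cycloaddition on the β-alkyl aryl ynoate may be outrun by thermal decay or desilylation of the diene, or by silyl or acyl transfer at the activated aryl ester, so that ring B does not form cleanly. Fallback: set out from 12 and build ring B on commercial methyl oct-2-ynoate, the substrate class with direct precedent (neat, 130 °C; dilute HCl), to give methyl 4-hydroxy-2-methoxy-6-pentylbenzoate F1. Methylation (MeI, K2CO3, acetone) would give methyl 2,4-dimethoxy-6-pentylbenzoate F2, and saponification (KOH, DMSO/H2O, 100 °C) would give 2,4-dimethoxy-6-pentylbenzoic acid F3. Acylation of 7 with the mixed anhydride of F3 ((CF3CO)2O, toluene, rt) would come back to the route at 17, at the price of a hindered acyl transfer.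

2. Step 3. The bis(silyloxy) diene may suffer O-to-C silyl migration or protodesilylation before it adds, or the adduct may aromatise by loss of trimethylsilanol instead of methanol and leave the 2-oxygen methylated. Fallback: set out from 2 and use the more robust diene 12 (toluene, 120 °C; dilute HCl) to give allyl 4-hydroxy-2-methoxy-6-pentylbenzoate F4. Chelation-directed cleavage of the methoxy group ortho to the ester carbonyl (BCl3, CH2Cl2, −78 → 0 °C) would come back to the route at 7.

3. Step 5. Acetyl chloride may be dehydrohalogenated to ketene, which adds (2+2) to the ketene acetal, or the acid-sensitive ketene acetal may polymerise before C-acylation. Fallback: set out from 10 and acylate 1,1-dichloroethene (AlCl3, CH2Cl2, 0 °C, then loss of HCl on distillation) to give 4,4-dichlorobut-3-en-2-one F5. Two addition–elimination events with NaOMe (2.1 equiv, MeOH, 0 °C) would come back to the route at 11.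

Further compounds
F1 | step 7 | methyl 4-hydroxy-2-methoxy-6-pentylbenzoate | CCCCCc1cc(O)cc(OC)c1C(=O)OC
F2 | step 7 | methyl 2,4-dimethoxy-6-pentylbenzoate | CCCCCc1cc(OC)cc(OC)c1C(=O)OC
F3 | step 7 | 2,4-dimethoxy-6-pentylbenzoic acid | CCCCCc1cc(OC)cc(OC)c1C(=O)O
F4 | step 3 | allyl 4-hydroxy-2-methoxy-6-pentylbenzoate | CCCCCc1cc(O)cc(OC)c1C(=O)OCC=C
F5 | step 5 | 4,4-dichlorobut-3-en-2-one | CC(=O)C=C(Cl)Cl
A1 | direct plan | methyl olivetolate (methyl 2,4-dihydroxy-6-pentylbenzoate) | CCCCCc1cc(O)cc(O)c1C(=O)OC
A2 | direct plan | 2,4-dimethoxy-6-pentylbenzoic acid | CCCCCc1cc(OC)cc(OC)c1C(=O)O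
A3 | direct plan | olivetol (5-pentylbenzene-1,3-diol) | CCCCCc1cc(O)cc(O)c1
A4 | direct plan | olivetolic acid (2,4-dihydroxy-6-pentylbenzoic acid) | CCCCCc1cc(O)cc(O)c1C(=O)O
A5 | direct plan | benzyl olivetolate (benzyl 2,4-dihydroxy-6-pentylbenzoate) | CCCCCc1cc(O)cc(O)c1C(=O)OCc1ccccc1
A6 | direct plan | benzyl 4-[(2,4-dimethoxy-6-pentylbenzoyl)oxy]-2-hydroxy-6-pentylbenzoate | CCCCCc1cc(OC(=O)c2c(CCCCC)cc(OC)cc2OC)cc(O)c1C(=O)OCc1ccccc1
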